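Late in the closed flasks beta, eta and theta the number to watch has stopped moving: no step takes target away, so its final share is the split of starting material between two exits, the catalytic cycle and self-condensation; tank zeta has its outlet as a third exit.

    partner + free catalyst ⇌ catalyst intermediate A (K1 = 8.4 L mol⁻¹, k1 = 2700 L mol⁻¹ s⁻¹)
    starting material + catalyst intermediate A → catalyst intermediate B (k2 = 2.0 × 10⁵ L mol⁻¹ s⁻¹)
    catalyst intermediate B → free catalyst + target (k3 = 140 s⁻¹)
    2 starting material → self-condensation product (k4 = 3.7 L mol⁻¹ s⁻¹)

the same everywhere: free catalyst 0.05 mol%
- beta: starting material 0.050 M; partner 3.00 equiv; time 25 s; everything together in a closed stirred flask, run for 25 s
- zeta: starting material 0.050 M; partner 3.00 equiv; a single well-mixed tank run continuously and read at steady state, 25 s in it on average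
- eta: starting material 0.050 M (fed, over 20.0 s); partner 3.00 equiv; time 25 s; a stirred flask in which starting material is dosed at a steady rate over 20.0 s without added volume, worked up at 25 s
- theta: starting material 0.050 M; partner 3.00 equiv (fed, over 20.0 s); time 25 s; a stirred flask in which partner is dosed at a steady rate over 20.0 s without added volume, worked up at 25 s

- a species is counted by the starting material in it: one self-condensation product counts as two
- a step written with two of one species runs at k times the square of its concentration and takes two of it each time
- the stated concentrations are those of everything mixed, before any reaction; amounts are the same in each set-up
- the feed brings no volume worth counting
- run time (beta): 25 s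

* order of the set-ups by the amount of target at the outlet or at the end, in percent of the starting material put in, highest first (beta / zeta / eta / theta)
* amount of target at the outlet or at the end, in percent of the starting material put in, beta
* amount of target at the outlet or at the end, in percent of the starting material put in, zeta
* amount of target at the outlet or at the end, in percent of the starting material put in, eta
* amount of target at the outlet or at the end, in percent of the starting material put in, theta

Write a for free starting material as a fraction of its charge. Two views of the catalyst compete.

The equilibrium view holds that the catalyst sits at the balance of its first step. With 1.3 as that balance, 0.558 of the catalyst is catalyst intermediate A. At full charge the cycle then outruns self-condensation by 7.53, which promises beta about 88.3% or better.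

I hold the ceiling view. At full charge, catalyst intermediate A goes on far faster than it falls back, at 10000 s⁻¹ against 321 s⁻¹, so that balance cannot form. Each turn instead costs the pseudo-first-order loading by partner, 405 s⁻¹, in series with the release at 140 s⁻¹. This gives 104 s⁻¹ per catalyst and a ceiling of 0.0520 s⁻¹ of the charge. Self-condensation at full charge takes 0.370 s⁻¹, more than the ceiling.

Dividing one rate by the other removes time. The exits are equal at the crossover fraction, the value of a at which self-condensation matches the ceiling, 0.375. While partner stands at full charge and the cycle runs at its ceiling, the share going to target at a is one over one plus the square of a over this crossover.

Simpson's weights over a falling from full charge to zero, with partner and the ceiling held as they are at the start, give an estimate for beta of 42.7%. In eta the dosing, 0.0500 s⁻¹ of the charge, is below the ceiling, as is the throughput of zeta, 0.0400 s⁻¹. I place both high but cannot part them by this reckoning. In theta the ceiling grows from nothing as partner arrives, so I put theta last.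

The forecast takes the ceiling side, saying yield depends on “keeping starting material at only a few mM”. It gives zeta > eta > beta > theta, with 43.5%, 89.6%, 88.5% and 32% for beta, zeta, eta and theta; its beta differs slightly from my 42.7%.

The simulation gives eta > zeta > beta > theta, with 44.5%, 89.6%, 92.3% and 30.8%, so beta lies near the ceiling figure, and eta, not zeta, comes first. The equilibrium view has its region below 0.0321 of the charge: in eta at 25.0 s, with a at 0.0464%, catalyst intermediate A over free catalyst reads 0.860 against a balance of 0.872. The peak a in eta, 0.131, stood below the crossover, which with partner taken at full charge reckons to a share to target of 89.1% at that peak. With 0.12 mol% of free catalyst, the full-partner crossover for the neighbour of theta reckons to 0.581, and that flask ended at 39.0% target.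

The numbers of this flask are made up; no experiment stands behind them.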